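Start with the charge.

    spent carrier + salt in the second phase ⇌ fresh carrier + spent salt in the second phase (K1 = 0.081, k1 = 1000 M⁻¹ s⁻¹)
    starting material + fresh carrier → product + spent carrier (k2 = 940 M⁻¹ s⁻¹)
    fresh carrier → spent catalyst (k3 = 0.065 s⁻¹)
    spent carrier + spent carrier ⇌ resting dimer (K4 = 3200 M⁻¹, k4 = 11000 M⁻¹ s⁻¹)
    crystals ⇌ product, rate k5*(cs5 - [product]) while solid is left; crystals form when [product] > cs5 (cs5 = 3.4 mM, k5 = 1.7 s⁻¹)

starting material 5.0 mM; salt in the second phase 10.0 mM; spent carrier 0.11 mM; time 25 s; volume of the second phase over the first 0.25

- product is meant together with its crystals
- for a step with 2 of a species take k times the square, and two of it per event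
- in the second phase: salt in the second phase, spent salt in the second phase; everything else is in the first
- charges count per volume of the first phase; a concentration in a rate is the amount of a species over the volume of its own phase; every rate counts per litre of the first phase
- solid, in amounts per volume of the solution: crystals
- run time (flask): 25 s

1. how much product and crystals together there is at 25 s, in percent of the starting material charged
2. concentration of product in solution at 2.5 s, in percent of saturation
3. the change that raises the amount of product and crystals together at 25 s, in percent of the starting material charged most ("none" if none brings more than 2 percentage points) (Tuesday's / Wednesday's / Saturday's / none)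
4. amount of product and crystals together at 25 s, in percent of the starting material charged, after Tuesday's

Climb the ladder of times. At the charged amount of starting material, fresh carrier reacts with a half-life of 0.15 s, far shorter than the 11 s of its decay, so it mostly turns over. Resting dimer reopens with a half-life of 0.202 s, far shorter than the run, so it follows spent carrier closely. If spent carrier stands near half its charge, the carrier held in dimer, two to each dimer, is about 0.352 of the spent carrier.

Next, spent salt collects in the small second phase. Take spent salt equal in amount to product x. Once x passes 0.0952 mM, well below the charge of starting material, the back step of step 1 removes fresh carrier faster than step 2 does at that charge. I then put step 1 near equilibrium, with fresh over spent carrier equal to K1 times Y/x, where Y is the salt left. The phase volumes cancel.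

Now freeze spent carrier, the resting state, at F. I guess that fresh carrier and spent catalyst together match it, one falling as the other grows, which gives F = 0.0468 mM. Call g = k2·K1·F the stall constant, 0.00356 s⁻¹. Then x times dx/dt equals g times A times Y, with A the starting material left, so x grows as the root of time while A and Y are held.

With A and Y held at their charges, x reaches 2.98 mM at 25 s. Taking A and Y midway through their fall gives 2.31 mM, or 46.1% of the charge. The same sum at 2.5 s gives 0.876 mM, or 25.8% of saturation.

Doubled salt doubles fresh over spent carrier at equal spent salt, so I count fresh carrier and spent catalyst double. That gives a stall constant of 0.00250 s⁻¹ and a product of 2.71 mM, or 54.3%. Both amounts stay below the solubility, so step 5 has no crystals to act on, and my choice is Tuesday's.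

The forecast gives, in the order asked, 43%, 20%, Tuesday's and 53%, starting from “Spent salt building up in the small second phase pushes the carrier back to its spent form”. Its saturation figure is lower than mine, and its two yields are lower than mine as well .

The simulation gives, in the same order, 43.5%, 19.0%, Tuesday's with a gain of 9.8 percentage points, and 53.3%, so the forecast holds within its margins. At 25.0 s this flask still holds 57% of its starting material and 78% of its salt. Its spent carrier reads 44.3% of the catalyst charged at 12.5 s and 41.0% at 25.0 s, against a frozen 42.5%. The neighbouring flask charges 2.0 mM of starting material, all else as in this flask, and its salt over spent salt at 25.0 s stands twice that of this flask. Correcting g as for doubled salt gives 59.0% of its charge, and that neighbouring flask stands at 55.4%.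

Its constants belong to no real substance, and the outcome is calculated.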